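**Retrosynthetic overview**
1. Target 21 ⇐ ketol 19 (11-hydroxy level): the C10=C11 bond is carried as a C11–OH and appears in the last step by acetylation and E1cB loss of AcOH, which also installs the C15 acetate.
2. 19 ⇐ acyclic allyl β-keto ester 16: the C8–C12 bond is closed by Pd(0) cyclisation of the (12E)-alkenyl cis-14,15-epoxide, and the activating C8 allyl ester is removed in the same pot. This closes the only carbocycle (C8–C12); the epoxide is a temporary ring opened in the same event.
3. Enabling feature: ring atom C12 carries the exocyclic C13=C14–C15(O) allylic unit and C8 lies next to the C9 carbonyl. C8 (α′) and C12 (γ) are both donor positions of the ring enone, so the allylic unit is used to make C12 an electrophilic π-allyl terminus, and the epoxide relays configuration from C14/C15 to C12.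
4. 16 ⇐ allyl acetoacetate 13 (C8–C10) + epoxy enal 12 (C11–C20, dianion aldol at C10–C11) + allylic bromide 6 (C1–C7, alkylation at C8).
5. 12 ⇐ oct-2-yn-1-ol 7 (Lindlar, Sharpless epoxidation, oxidation, Wittig); 6 ⇐ Z-selective Wittig of 1 with 2.

Key step: step 10

Remark: prostanoid numbering is used (C1 = ester carbon, ring = C8–C12, C15 = acetoxy carbon). The target is (8R,12S,15S); CIP descriptors at C12 change along the route where substituent priorities change, while the spatial arrangement stays that of the target.

**Step 1**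
Reactants: 1 (4-carboxybutyl)triphenylphosphonium bromide; 2 (tert-butyldimethylsilyloxy)acetaldehyde
Product: 4 (5Z)-7-[(tert-butyldimethylsilyl)oxy]hept-5-enoic acid, via carboxylate ylide 3 (not isolated)
Conditions: NaHMDS (2.1 equiv.), THF, 0 °C; then 2, −78 °C → rt; aq. HCl to pH 4
Reagents that add atoms: none
Why: Wittig olefination of an aldehyde with a non-stabilised ylide under salt-free conditions should pass through the kinetically preferred cis-oxaphosphetane and give the (5Z)-alkene; no stereocentre is formed.

**Step 2**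
Reactants: 4 (5Z)-7-[(tert-butyldimethylsilyl)oxy]hept-5-enoic acid
Product: 5 methyl (5Z)-7-hydroxyhept-5-enoate
Conditions: H2SO4 (cat.), MeOH, rt
Reagents that add atoms: methanol (CO)
Why: Fischer esterification in acidic methanol should at the same time methanolyse the primary silyl ether without touching the Z-alkene.

**Step 3**
Reactants: 5 methyl (5Z)-7-hydroxyhept-5-enoate
Product: 6 methyl (5Z)-7-bromohept-5-enoate
Conditions: CBr4, PPh3, CH2Cl2, 0 °C
Reagents that add atoms: carbon tetrabromide (BrC(Br)(Br)Br)
Why: The Appel reaction replaces the primary allylic hydroxyl by bromide through SN2 attack on the oxyphosphonium ion under neutral conditions, so the Z geometry should be kept.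

**Step 4**
Reactants: 7 oct-2-yn-1-ol
Product: 8 (2Z)-oct-2-en-1-ol
Conditions: H2 (1 atm), Lindlar catalyst, quinoline, EtOAc, rt
Reagents that add atoms: none
Why: Lindlar semihydrogenation adds H2 syn to the alkyne on poisoned palladium and should stop at the (Z)-allylic alcohol.

**Step 5**
Reactants: 8 (2Z)-oct-2-en-1-ol
Product: 9 [(2R,3S)-3-pentyloxiran-2-yl]methanol (cis-epoxide)
Conditions: Ti(OiPr)4 (10 mol %), D-(−)-diethyl tartrate (12 mol %), t-BuOOH, 4 Å MS, CH2Cl2, −15 °C
Reagents that add atoms: tert-butyl hydroperoxide (CC(C)(C)OO)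
Why: In the Sharpless asymmetric epoxidation the titanium–D-tartrate complex delivers oxygen to the face of the Z-allylic alcohol that gives the (2R,3S)-cis-epoxide, so the reagent sets the future C14 and C15 centres; Z-allylic alcohols are the slowest and least selective substrate class, hence the long reaction time.

**Step 6**
Reactants: 9 [(2R,3S)-3-pentyloxiran-2-yl]methanol
Product: 10 (2S,3S)-3-pentyloxirane-2-carbaldehyde (cis-epoxide, same spatial arrangement as 9)
Conditions: TEMPO (10 mol %), PhI(OAc)2, CH2Cl2, rt
Reagents that add atoms: none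
Why: Oxoammonium (TEMPO) oxidation converts the primary alcohol to the aldehyde under near-neutral conditions, under which the α-epoxy aldehyde should neither epimerise nor open.

**Step 7**
Reactants: 10 (2S,3S)-3-pentyloxirane-2-carbaldehyde; 11 (triphenylphosphoranylidene)acetaldehyde
Product: 12 (2E)-3-[(2R,3S)-3-pentyloxiran-2-yl]prop-2-enal
Conditions: toluene, rt
Reagents that add atoms: none
Why: Wittig olefination with the stabilised formyl ylide should give the (E)-enal, and single homologation should prevail because the product enal is less electrophilic than the α-epoxy aldehyde.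

**Step 8**
Reactants: 13 allyl acetoacetate; 12 (2E)-3-[(2R,3S)-3-pentyloxiran-2-yl]prop-2-enal
Product: 15 allyl (6E)-5-hydroxy-3-oxo-7-[(2R,3S)-3-pentyloxiran-2-yl]hept-6-enoate (5RS), via dilithium dianion 14 (not isolated)
Conditions: LDA (2.1 equiv.), THF, −78 → −20 °C; then 12, −78 °C; AcOH quench
Reagents that add atoms: none
Why: In this acetoacetate dianion aldol the more reactive γ-carbanion adds 1,2 to the enal at low temperature (cold enough to avoid Carroll rearrangement of the allyl ester) and forms the C10–C11 bond; the new C11 carbinol is formed without control, which is harmless because this centre is removed in step 11.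

**Step 9**
Reactants: 15 allyl (6E)-5-hydroxy-3-oxo-7-[(2R,3S)-3-pentyloxiran-2-yl]hept-6-enoate; 6 methyl (5Z)-7-bromohept-5-enoate
Product: 16 allyl (6E)-5-hydroxy-2-[(2Z)-7-methoxy-7-oxohept-2-en-1-yl]-3-oxo-7-[(2R,3S)-3-pentyloxiran-2-yl]hept-6-enoate (2RS,5RS)
Conditions: K2CO3, acetone, 0 °C → rt
Reagents that add atoms: none
Why: C-alkylation of the β-keto ester enolate with the primary allylic bromide (SN2, Z geometry kept) attaches the upper chain at C8; C8 is formed as a mixture, which is harmless because it becomes quaternary in step 10 and is reset afterwards.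

**Step 10**
Reactants: 16 allyl (6E)-5-hydroxy-2-[(2Z)-7-methoxy-7-oxohept-2-en-1-yl]-3-oxo-7-[(2R,3S)-3-pentyloxiran-2-yl]hept-6-enoate
Product: 19 methyl (5Z,8R,11RS,12R,13E,15S)-11,15-dihydroxy-9-oxoprosta-5,13-dien-1-oate, via cyclised allyl β-keto ester 17 (not isolated), via β-keto acid 18 (not isolated)
Conditions: Pd(PPh3)4 (5 mol %), THF (0.02 M), 0 °C → rt; then HCO2H, Et3N, rt
Reagents that add atoms: none
Why: Pd(0) opens the vinyl epoxide with inversion at C14 to a zwitterionic syn,syn-π-allylpalladium (C12–C14) with an alkoxide at C15, the alkoxide deprotonates the β-keto ester at C8, and the enolate attacks C12 on the face opposite to palladium, which closes the C8–C12 bond and releases the (13E)-allylic 15-alcohol; formate then lets the same catalyst hydrogenolyse the allyl ester, and the β-keto acid 18 loses CO2. The closest known reaction type is the Tsuji–Trost cyclisation of 1,3-diene monoepoxides bearing a β-keto ester to 3-(3-hydroxyalk-1-enyl)cyclopentanones with 1,4-chirality transfer, followed by palladium/formate decarboxylation of allyl β-keto esters. The single ring closure is a 5-exo-trig C-alkylation (exo with respect to the allyl unit). C12 is set by the C14 configuration of the cis-epoxide together with the E geometry of C12=C13 through double inversion (net syn-SN2′, so 14R gives the C12 configuration of the target), C15 is carried over unchanged, the quaternary C8 and the C11 carbinol arise as mixtures that do not matter, and after decarboxylation C8 should settle trans to the C12 chain by ketonisation and equilibration of the enol under the amine–formate buffer (thermodynamic control). The step needs attack at C12 instead of C14 (five- against seven-membered ring), C- over O-alkylation (an O-allyl enol ether would be re-ionised by palladium and funnelled to the ketone), and epoxide ionisation before allyl-ester ionisation, which the strain-driven opening at 0 °C and the late addition of formate should secure.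

**Step 11**
Reactants: 19 methyl (5Z,8R,11RS,12R,13E,15S)-11,15-dihydroxy-9-oxoprosta-5,13-dien-1-oate
Product: 21 methyl (5Z,8R,12S,13E,15S)-15-acetoxy-9-oxoprosta-5,10,13-trien-1-oate (target), via 11,15-diacetate 20 (not isolated)
Conditions: Ac2O, Et3N, DMAP (cat.), CH2Cl2, 0 °C → rt
Reagents that add atoms: acetic anhydride (CC(=O)OC(C)=O)
Why: DMAP-catalysed acetylation of both hydroxyls is followed by E1cB loss of acetic acid from the β-acetoxy ketone through the C10 enolate, so both C11 epimers converge on the C10=C11 enone while the C15 acetate stays, and C8 keeps (or reaches by enolisation under the amine) the more stable trans arrangement.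

**Compound list**
1 | (4-carboxybutyl)triphenylphosphonium bromide | [Br-].OC(=O)CCCC[P+](c1ccccc1)(c1ccccc1)c1ccccc1 | starting material
2 | (tert-butyldimethylsilyloxy)acetaldehyde | O=CCO[Si](C)(C)C(C)(C)C | starting material
3 | sodium 5-(triphenyl-λ5-phosphanylidene)pentanoate (carboxylate ylide) | [Na+].[O-]C(=O)CCCC=P(c1ccccc1)(c1ccccc1)c1ccccc1 | intermediate
4 | (5Z)-7-[(tert-butyldimethylsilyl)oxy]hept-5-enoic acid | OC(=O)CCC/C=C\CO[Si](C)(C)C(C)(C)C | intermediate
5 | methyl (5Z)-7-hydroxyhept-5-enoate | COC(=O)CCC/C=C\CO | intermediate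
6 | methyl (5Z)-7-bromohept-5-enoate | COC(=O)CCC/C=C\CBr | intermediate
7 | oct-2-yn-1-ol | CCCCCC#CCO | starting material
8 | (2Z)-oct-2-en-1-ol | CCCCC/C=C\CO | intermediate
9 | [(2R,3S)-3-pentyloxiran-2-yl]methanol | OC[C@H]1O[C@H]1CCCCC | intermediate
10 | (2S,3S)-3-pentyloxirane-2-carbaldehyde | O=C[C@H]1O[C@H]1CCCCC | intermediate
11 | (triphenylphosphoranylidene)acetaldehyde | O=CC=P(c1ccccc1)(c1ccccc1)c1ccccc1 | starting material
12 | (2E)-3-[(2R,3S)-3-pentyloxiran-2-yl]prop-2-enal | O=C/C=C/[C@H]1O[C@H]1CCCCC | intermediate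
13 | allyl acetoacetate (prop-2-en-1-yl 3-oxobutanoate) | CC(=O)CC(=O)OCC=C | starting material
14 | dilithium dianion of allyl acetoacetate | [Li+].[Li+].[CH2-]C(=O)[CH-]C(=O)OCC=C | intermediate
15 | allyl (6E)-5-hydroxy-3-oxo-7-[(2R,3S)-3-pentyloxiran-2-yl]hept-6-enoate (5RS) | C=CCOC(=O)CC(=O)CC(O)/C=C/[C@H]1O[C@H]1CCCCC | intermediate
16 | allyl (6E)-5-hydroxy-2-[(2Z)-7-methoxy-7-oxohept-2-en-1-yl]-3-oxo-7-[(2R,3S)-3-pentyloxiran-2-yl]hept-6-enoate (2RS,5RS) | C=CCOC(=O)C(C/C=C\CCCC(=O)OC)C(=O)CC(O)/C=C/[C@H]1O[C@H]1CCCCC | intermediate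
17 | methyl (5Z,8RS,11RS,12R,13E,15S)-8-[(allyloxy)carbonyl]-11,15-dihydroxy-9-oxoprosta-5,13-dien-1-oate | CCCCC[C@@H](/C=C/[C@H]1C(O)CC(=O)C1(C/C=C\CCCC(=O)OC)C(=O)OCC=C)O | intermediate
18 | (5Z,8RS,11RS,12R,13E,15S)-11,15-dihydroxy-1-methoxy-1,9-dioxoprosta-5,13-diene-8-carboxylic acid | CCCCC[C@@H](/C=C/[C@H]1C(O)CC(=O)C1(C/C=C\CCCC(=O)OC)C(=O)O)O | intermediate
19 | methyl (5Z,8R,11RS,12R,13E,15S)-11,15-dihydroxy-9-oxoprosta-5,13-dien-1-oate | CCCCC[C@@H](/C=C/[C@H]1C(O)CC(=O)[C@@H]1C/C=C\CCCC(=O)OC)O | intermediate
20 | methyl (5Z,8R,11RS,12R,13E,15S)-11,15-diacetoxy-9-oxoprosta-5,13-dien-1-oate | CCCCC[C@@H](/C=C/[C@H]1C(OC(C)=O)CC(=O)[C@@H]1C/C=C\CCCC(=O)OC)OC(C)=O | intermediate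
21 | methyl (5Z,8R,12S,13E,15S)-15-acetoxy-9-oxoprosta-5,10,13-trien-1-oate | CCCCC[C@@H](/C=C/[C@H]1C=CC(=O)[C@@H]1C/C=C\CCCC(=O)OC)OC(C)=O | target

**Step count**
Total steps: 11. Longest linear sequence: 8 steps (steps 4–11, from oct-2-yn-1-ol 7).

**Steps most likely to fail**

Step 10. The fully substituted enolate at C8 may close too slowly. O-alkylation, β-hydride elimination of the π-allyl intermediate, premature ionisation of the allyl ester, or attack on the not yet equilibrated anti-π-allyl complex (loss of the C14→C12 transfer) could then compete. The fallback closes the ring before the upper chain is attached; it sets out from 15 and returns at 17. Compound 15, whose nucleophilic carbon is unsubstituted, is cyclised with Pd(PPh3)4 in THF at 0 °C to allyl (5R)-4-hydroxy-5-[(1E,3S)-3-hydroxyoct-1-en-1-yl]-2-oxocyclopentane-1-carboxylate F1. The ring β-keto ester carbon of F1 is then alkylated with bromide 6 (K2CO3, acetone) to give 17, now isolated. Treatment of 17 with Pd(PPh3)4 and HCO2H/Et3N, as in the second stage of step 10, leads through 18 to 19.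

Step 9. Under the basic alkylation conditions the unprotected β-hydroxy ketone may undergo retro-aldol cleavage of C10–C11, β-elimination to the dienone or lactonisation onto the allyl ester, and the β-keto ester may be alkylated twice. The fallback masks the C11 hydroxyl; it sets out from 15 and returns at 16. Silylation (TBSCl, imidazole, DMF) gives allyl (6E)-5-[(tert-butyldimethylsilyl)oxy]-3-oxo-7-[(2R,3S)-3-pentyloxiran-2-yl]hept-6-enoate F2. Alkylation with 6 (K2CO3, acetone) gives allyl (6E)-5-[(tert-butyldimethylsilyl)oxy]-2-[(2Z)-7-methoxy-7-oxohept-2-en-1-yl]-3-oxo-7-[(2R,3S)-3-pentyloxiran-2-yl]hept-6-enoate F3. Buffered desilylation (TBAF, AcOH, THF, 0 °C) then gives 16.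

Step 11. Under the amine base the equilibration at C8 may stay incomplete, or γ-deprotonation at C12 may move the ring double bond into conjugation with the side chain and on to the tetrasubstituted C8=C12 enone. The fallback uses acid; it sets out from 19 and returns at 21. Heating 19 in AcOH/H2O (9:1) at 60 °C should dehydrate the ketol and equilibrate C8 through the enol without forming a dienolate, giving methyl (5Z,8R,12S,13E,15S)-15-hydroxy-9-oxoprosta-5,10,13-trien-1-oate F4. Acetylation (Ac2O, pyridine, 0 °C) then gives 21.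

**Further compounds**
F1 | step 10 | allyl (5R)-4-hydroxy-5-[(1E,3S)-3-hydroxyoct-1-en-1-yl]-2-oxocyclopentane-1-carboxylate | CCCCC[C@@H](/C=C/[C@H]1C(O)CC(=O)C1C(=O)OCC=C)O
F2 | step 9 | allyl (6E)-5-[(tert-butyldimethylsilyl)oxy]-3-oxo-7-[(2R,3S)-3-pentyloxiran-2-yl]hept-6-enoate | C=CCOC(=O)CC(=O)CC(O[Si](C)(C)C(C)(C)C)/C=C/[C@H]1O[C@H]1CCCCC
F3 | step 9 | allyl (6E)-5-[(tert-butyldimethylsilyl)oxy]-2-[(2Z)-7-methoxy-7-oxohept-2-en-1-yl]-3-oxo-7-[(2R,3S)-3-pentyloxiran-2-yl]hept-6-enoate | C=CCOC(=O)C(C/C=C\CCCC(=O)OC)C(=O)CC(O[Si](C)(C)C(C)(C)C)/C=C/[C@H]1O[C@H]1CCCCC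
F4 | step 11 | methyl (5Z,8R,12S,13E,15S)-15-hydroxy-9-oxoprosta-5,10,13-trien-1-oate | CCCCC[C@@H](/C=C/[C@H]1C=CC(=O)[C@@H]1C/C=C\CCCC(=O)OC)O
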